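The readings are calculated on assumed constants, noise included.

Q and G are counted on the same basis, so the share asked for comes from one number, the ratio cG/cQ.

| setting | larch | birch | cedar | alder | dusk | midnight | autumn | dawn |
|---|---|---|---|---|---|---|---|---|
| E | 5.0 × 10⁻⁴ M | 5.0 × 10⁻⁴ M | 5.0 × 10⁻⁴ M | 2.5 × 10⁻⁴ M | 5.0 × 10⁻⁴ M | 5.0 × 10⁻⁴ M | 5.0 × 10⁻⁴ M | 5.0 × 10⁻⁴ M (fed, over 4.0 min) |
| J | 0.50 mM | 0.25 mM | 1 mM | 0.50 mM | 0.500 mM (fed, over 1.0 min) | 0.500 mM (fed, over 4.0 min) | 0.500 mM | 0.500 mM |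
| temperature | −15 °C | 0 °C | −15 °C | 0 °C | 0 °C | 0 °C | 0 °C |  |
| remark | run made earlier | run made earlier | run made earlier | run made earlier | all else is in the flask from the start; the feed brings no volume worth counting | all else is in the flask from the start; the feed brings no volume worth counting | everything together at the start | the addition at −30 °C, then warmed to 0 °C; the feed brings no volume worth counting |
| time |  |  |  |  | 10 min | 10 min | 10 min | 10 min |

| run | time / min | Q / % | G / % |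
|---|---|---|---|
| larch | 1.00 | 0 | 0 |
| larch | 1.33 | 0.4 | 0.4 |
| larch | 2.00 | 0.3 | 0 |
| larch | 3.00 | 1.1 | 0.7 |
| larch | 5.00 | 2.5 | 1.2 |
| larch | 8.00 | 4.2 | 1.5 |
| larch | 12.0 | 6.8 | 3.5 |
| birch | 1.33 | 1.8 | 0.6 |
| birch | 3.00 | 4.1 | 0.2 |
| birch | 4.00 | 5.6 | 0.9 |
| birch | 6.00 | 6.4 | 0.1 |
| birch | 8.00 | 6.9 | 0.7 |
| birch | 10.0 | 6.0 | 1.6 |
| cedar | 2.00 | 0.4 | 0 |
| cedar | 3.00 | 0.3 | 0.1 |
| cedar | 4.00 | 2.3 | 1.5 |
| cedar | 6.00 | 4.9 | 1.0 |
| cedar | 8.00 | 7.0 | 1.9 |
| cedar | 12.0 | 11.7 | 3.8 |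
| cedar | 20.0 | 16.5 | 6.4 |
| alder | 0.833 | 1.7 | 0 |
| alder | 2.50 | 7.4 | 1.0 |
| alder | 5.00 | 9.6 | 2.2 |
| alder | 8.00 | 10.9 | 0.7 |
| alder | 10.0 | 11.0 | 1.4 |

(each reading ± 0.5 percentage points)

1. which flask leads in share of Q in Q plus G ("all alike" within 1.5 percentage points) (dusk / midnight / autumn / dawn / all alike)
2. share of Q in Q plus G at the end, dusk
3. share of Q in Q plus G at the end, midnight
4. share of Q in Q plus G at the end, autumn
5. share of Q in Q plus G at the end, dawn



**What do the runs give for that ratio at 0 °C?** One late reading of G is mostly scatter, so I add up the late readings of birch and alder. Their G over their Q gives 0.132. This is the frozen ratio, cG/cQ at one temperature, and it makes the share 88.3%.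

**Does it depend on how much J is present?** Alder has 4.00 times birch's J per E, yet the readings give 0.137 for alder and 0.124 for birch. I therefore hold it fixed for dusk and midnight, whose feeds change cJ, and for autumn, where J goes in at the start.

**And temperature?** That does move it. The late readings of larch and cedar at −15 °C give 0.388, larger than at 0 °C.

**So dawn is the weak spot?** Its feed runs at −30 °C, colder than larch. Comparing birch with larch at 3.00 min, per unit of J, the step down from 0 °C to −15 °C slows formation by a factor of 4.78. The same factor once more puts dawn's cold part near 0.377% of E, against 7.60% in birch. I let it weigh nothing and commit to 88.3% in each flask.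

The forecast gave 88.3%, 88.3%, 88.3% and 87.5% for dusk, midnight, autumn and dawn, so all alike, on the ground that “G/Q stays constant with time and concentration”.

The flasks give 87.5% for dusk, 87.5% for midnight, 87.5% for autumn and 87.5% for dawn, so all alike, and their ratio is 0.143 against my 0.132.

    J → Z (k = 0.0194 s⁻¹, Ea = 79.0 kJ mol⁻¹)
    2 Z → X (k = 7.43 M⁻¹ s⁻¹, Ea = 48.0 kJ mol⁻¹)
    Q ⇌ G (K = 0.143, k = 0.0184 s⁻¹, Ea = 70.0 kJ mol⁻¹, ΔH = −40.0 kJ mol⁻¹)
    E ⇌ L (K = 29.0, k = 0.00826 s⁻¹, Ea = 81.0 kJ mol⁻¹, ΔH = −29.0 kJ mol⁻¹)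
    L → D (k = 0.0196 s⁻¹, Ea = 82.0 kJ mol⁻¹)
    L + Z → Q (k = 11.5 M⁻¹ s⁻¹, Ea = 39.0 kJ mol⁻¹)
    (constants at 0 °C)

At 0 °C the forward step from Q to G has a half-life of 0.628 min, shorter than the 4.4 min of L going to Q in dusk at 1.14 min, and the ratio in each flask stands at 0.143, which is thermodynamic control. Dawn held 0% Q at 4.00 min.

Going from −15 °C to 0 °C multiplied the ratio by 0.340. An equal step from 0 °C to 15 °C gives 0.0449, a share of 95.7%, and the flask like dusk kept at 15 °C gives 94.6%.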